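In a one-step world, starting material and salt in the second phase go over to product and spent salt in the second phase under a single constant. I began there, with a constant read from a plateau.

| flask | starting material | salt in the second phase | spent carrier | remark | volume of the second phase over the first |
|---|---|---|---|---|---|
| Wednesday's | 0.10 M | 0.15 M | 10 mM | the very flask that is asked about, followed so far |  |
| Sunday's | 0.10 M | 0.30 M | 10 mM | run made earlier |  |
| flask | 0.10 M | 0.150 M | 10 mM |  | 1.0 |

- Wednesday's (time / s: product / %): 10.0: 12.1; 20.0: 20.7; 50.0: 35.5; 120: 44.7
- Sunday's (time / min: product / %): 2.50: 62.0; 5.00: 61.7; 8.00: 63.4; 10.0: 61.6

(standard deviation of a reading: 1 percentage point)

- in the second phase: salt in the second phase, spent salt in the second phase; everything else is in the first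
- charges count per volume of the first phase; a concentration in a rate is the amount of a species over the volume of its own phase; every rate counts per litre of the first phase
- the analysis behind the earlier runs scatters by 1 percentage point, standard deviation
- steps that have been proposed: spent carrier + salt in the second phase <-> fresh carrier + spent salt in the second phase; starting material + fresh carrier <-> product + spent carrier
- the earlier runs hold the two phases in the same ratio of volumes as the flask asked about
- no earlier run changes the charge of spent carrier; that part of a forecast is a guess

- factor on the rate of making product when 30% of the starting material are converted if spent carrier is charged twice over
- factor on the rate when 30% of the starting material are converted if spent carrier is charged at 2.0 mM instead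

Sunday's 4 readings averaged 62.2% of the starting material charged. Counting product and spent salt each as that fraction, I got 0.430. This plateau constant, product times spent salt over starting material times salt, was what I carried forward. Wednesday's last reading, in the same formula, gave 0.343, less than Sunday's. The two ways parted, and I took Wednesday's as the one that cheats: its product rose 9.2 percentage points between 50.0 s and 120 s, while Sunday's readings lay within 1.8 points of each other, with a scatter of 1 point.

For Wednesday's flask at 30% conversion, I reckoned the same quotient at 0.249 of the plateau constant, and I took that share of the forward rate as handed back. The zero of my scale was proportion, a factor of 2 on doubling and 0.200 at the lower charge. But each fresh carrier stands for one more spent salt. Taking 0.5 of the carrier as fresh, I reckoned 1.83 and 0.213. No earlier run changed the carrier, so both are extrapolations.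

The forecast gave 1.75 (1.5 to 2.05) and 0.22 (0.19 to 0.27), near my figures but not the same, holding that “about half the carrier sits as fresh carrier at 30% conversion”.

Wednesday's flask gave 1.61 and 0.237, both inside the forecast's ranges; the first lay below my figure and the second above it.

    spent carrier + salt in the second phase ⇌ fresh carrier + spent salt in the second phase (K = 1.60, k = 1.30 M⁻¹ s⁻¹)
    starting material + fresh carrier ⇌ product + spent carrier (K = 0.330, k = 17.0 M⁻¹ s⁻¹)

At 1.00 min in Wednesday's flask, fresh carrier held 64.5% of the catalyst charged, more than the 35.5% of spent carrier. To prove the forecast wrong, a run at doubled carrier must show a factor outside its range, as the 1.00 from the fit of one step, first order each way, lies below it. Put to Wednesday's charges, the plateau constant gave 47.8% product, and the flask held 47.7% after 10.0 min.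

Readings and results were computed on assumed constants.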